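The route rests on cutting the skipped diene between its doubly allylic CH2 (C3 of the heptadienyl chain, flanked by the methyl-bearing C4=C5 alkene) and the sp2 CH (C2) of the E-alkene that hangs on the quaternary carbon of the tetrahydrofuran ring. One Suzuki–Miyaura allyl–alkenyl coupling joins an (E)-alkenyl pinacol boronate that already carries the complete trans-tetrahydrofuran–γ-lactone unit and all three stereocentres with an (E)-allylic bromide that carries the 3-furyl group. The step exploits two features: the sp3 carbon is the primary terminus of an allyl system, and the alkenyl carbon sits next to a fully substituted, non-epimerisable ring carbon.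

Key step: step 12

Remark on the chemistry: commercial geranyl acetate is taken as the pure (E)-isomer; the stereocentres of 2 and 3 are racemic and are erased in step 3, so enantiocontrol begins in step 4.

Step 1
Reactants: 1 geranyl acetate
Product: 2 rac-(E)-5-(3,3-dimethyloxiran-2-yl)-3-methylpent-2-en-1-yl acetate (6,7-epoxygeranyl acetate)
Conditions: mCPBA (1.05 equiv), NaHCO3, CH2Cl2, 0 °C
Reagents that add atoms: mCPBA, O=C(OO)c1cccc(Cl)c1
Why: Prilezhaev epoxidation, in which the peracid should pick the electron-rich distal trisubstituted alkene over the alkene deactivated by the allylic acetate; the new stereocentre is racemic and is erased in step 3.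

Step 2
Reactants: 2 rac-6,7-epoxygeranyl acetate
Product: 3 rac-(E)-6-hydroxy-3,7-dimethylocta-2,7-dien-1-yl acetate
Conditions: Al(OiPr)3 (1.5 equiv), toluene, 110 °C
Reagents that add atoms: none
Why: Aluminium alkoxide-mediated epoxide-to-allylic-alcohol isomerisation, in which the Lewis acid activates the epoxide and an alkoxide ligand removes a proton from a gem-methyl group in a syn elimination, should give the secondary isopropenyl carbinol.

Step 3
Reactants: 3 rac-(E)-6-hydroxy-3,7-dimethylocta-2,7-dien-1-yl acetate; 4 triethyl orthoacetate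
Product: 5 ethyl (4E,8E)-10-acetoxy-4,8-dimethyldeca-4,8-dienoate
Conditions: MeC(OEt)3 (6 equiv), EtCO2H (cat.), 140 °C, EtOH distilled off
Reagents that add atoms: none
Why: Johnson–Claisen rearrangement of the mixed ketene acetal through a chair transition state with the chain pseudo-equatorial should give the (E)-trisubstituted alkene and erases the carbinol stereocentre.

Step 4
Reactants: 5 ethyl (4E,8E)-10-acetoxy-4,8-dimethyldeca-4,8-dienoate
Product: 6 ethyl 3-[(2R,3R)-3-[(E)-5-acetoxy-3-methylpent-3-en-1-yl]-2-methyloxiran-2-yl]propanoate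
Conditions: D-fructose-derived Shi ketone (30 mol %), KHSO5 (as the triple salt 2KHSO5·KHSO4·K2SO4), K2CO3, Bu4NHSO4, MeCN/CH2(OMe)2/aq. Na2B4O7 buffer, 0 °C
Reagents that add atoms: potassium peroxymonosulfate KHSO5, [K+].[O-]S(=O)(=O)OO
Why: Shi asymmetric epoxidation, in which the chiral dioxirane transfers oxygen through a spiro transition state to the electron-rich C4=C5 alkene (the allylic acetate alkene is deactivated), should give the (R,R)-epoxide by reagent control.

Step 5
Reactants: 6 ethyl 3-[(2R,3R)-3-[(E)-5-acetoxy-3-methylpent-3-en-1-yl]-2-methyloxiran-2-yl]propanoate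
Product: 8 (S)-5-[(R,E)-1,6-dihydroxy-4-methylhex-4-en-1-yl]-5-methyldihydrofuran-2(3H)-one, via epoxy acid 7 (not isolated)
Conditions: LiOH·H2O (3 equiv), THF/H2O, 0 °C → rt; then 1 M HCl to pH 3, rt
Reagents that add atoms: lithium hydroxide, [Li+].[OH-]
Why: Saponification frees the carboxylate and the allylic alcohol, and on acidification the carboxylic acid opens the epoxide 5-exo at its tertiary carbon with inversion (acid-catalysed epoxy-acid lactonisation), which turns the (R) epoxide carbon into the (S) lactone carbon while the (R) carbinol carbon keeps its C–O bond; this anti addition across the former E-alkene is what the target requires.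

Step 6
Reactants: 8 (S)-5-[(R,E)-1,6-dihydroxy-4-methylhex-4-en-1-yl]-5-methyldihydrofuran-2(3H)-one
Product: 10 (S)-5-[(2R,5R)-5-[(S)-1,2-dihydroxyethyl]-5-methyltetrahydrofuran-2-yl]-5-methyldihydrofuran-2(3H)-one, via epoxy alcohol 9 (not isolated)
Conditions: Ti(OiPr)4 (1.0 equiv), L-(+)-diethyl tartrate (1.2 equiv), t-BuOOH (2 equiv), 4 Å MS, CH2Cl2, −20 °C; then CSA (10 mol %), 0 °C → rt
Reagents that add atoms: tert-butyl hydroperoxide, CC(C)(C)OO
Why: Katsuki–Sharpless asymmetric epoxidation with L-(+)-tartrate should give the (2S,3S)-epoxy alcohol by reagent control, and the secondary hydroxyl then opens it 5-exo-tet at the tertiary carbon with inversion (acid-catalysed epoxide-opening cyclisation), which sets the (R) quaternary ring carbon and the trans relationship of the two side chains.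

Step 7
Reactants: 10 (S)-5-[(2R,5R)-5-[(S)-1,2-dihydroxyethyl]-5-methyltetrahydrofuran-2-yl]-5-methyldihydrofuran-2(3H)-one
Product: 11 (2R,5R)-2-methyl-5-[(S)-2-methyl-5-oxotetrahydrofuran-2-yl]tetrahydrofuran-2-carbaldehyde
Conditions: NaIO4 (1.5 equiv), THF/H2O, 0 °C → rt
Reagents that add atoms: none
Why: Periodate (Malaprade) glycol cleavage gives an aldehyde on a fully substituted carbon that has no α-hydrogen and cannot epimerise, and the lactone is inert.

Step 8
Reactants: 11 (2R,5R)-2-methyl-5-[(S)-2-methyl-5-oxotetrahydrofuran-2-yl]tetrahydrofuran-2-carbaldehyde; 12 2-(dichloromethyl)-4,4,5,5-tetramethyl-1,3,2-dioxaborolane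
Product: 13 (S)-5-methyl-5-[(2R,5R)-5-methyl-5-[(E)-2-(4,4,5,5-tetramethyl-1,3,2-dioxaborolan-2-yl)ethenyl]tetrahydrofuran-2-yl]dihydrofuran-2(3H)-one
Conditions: CrCl2 (8 equiv), LiI (4 equiv), THF, rt
Reagents that add atoms: none
Why: Takai–Utimoto boron olefination, in which divalent chromium reduces the gem-dihalide to a gem-dichromium species that adds to the aldehyde and eliminates, should give the (E)-alkenyl boronate because the ring residue and the Bpin group lie anti in the addition; lactones are tolerated.

Step 9
Reactants: 14 furan-3-ylmethanol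
Product: 16 3-(chloromethyl)furan, via furan-3-ylmethyl methanesulfonate 15 (not isolated)
Conditions: MsCl, 2,4,6-collidine, LiCl, DMF, 0 °C
Reagents that add atoms: lithium chloride, [Li+].[Cl-]
Why: Collington–Meyers chlorination, in which the alcohol is mesylated and the mesylate is displaced by chloride (SN2) under non-acidic conditions that the furan tolerates.

Step 10
Reactants: 16 3-(chloromethyl)furan; 17 2-methyl-2-vinyloxirane (racemic)
Product: 19 (E)-5-(furan-3-yl)-2-methylpent-2-en-1-ol, via furan-3-ylmethylmagnesium chloride 18 (not isolated)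
Conditions: Mg, THF, 0 °C → rt (slow addition of 16); then CuI (10 mol %), 17, −30 → 0 °C; aq. NH4Cl
Reagents that add atoms: none
Why: Copper-catalysed SN2′ opening of a vinyl oxirane by a Grignard reagent, in which the furylmethyl group adds to the terminal alkene carbon anti to the epoxide in its s-trans conformer, should give the (E)-2-methyl allylic alcohol.

Step 11
Reactants: 19 (E)-5-(furan-3-yl)-2-methylpent-2-en-1-ol
Product: 20 3-[(E)-5-bromo-4-methylpent-3-en-1-yl]furan
Conditions: CBr4, PPh3, CH2Cl2, −20 → 0 °C
Reagents that add atoms: carbon tetrabromide, BrC(Br)(Br)Br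
Why: Appel bromination under neutral conditions converts the primary allylic alcohol to the bromide by SN2 at carbon without allylic transposition or loss of alkene geometry, and spares the acid-sensitive furan.

Step 12
Reactants: 13 (E)-alkenyl pinacol boronate of the tetrahydrofuran–lactone; 20 3-[(E)-5-bromo-4-methylpent-3-en-1-yl]furan
Product: 21 (S)-5-[(2R,5R)-5-[(1E,4E)-7-(furan-3-yl)-4-methylhepta-1,4-dien-1-yl]-5-methyltetrahydrofuran-2-yl]-5-methyldihydrofuran-2(3H)-one
Conditions: Pd(PPh3)4 (5 mol %), CsF (3 equiv), THF, 60 °C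
Reagents that add atoms: none
Why: Zerovalent palladium inserts into the allylic C–Br bond of 20 to give a 1-substituted 2-methyl-π-allyl complex of divalent palladium, the fluoride-activated boronate 13 transmetalates with retention of its E-alkene, and reductive elimination forms the C(sp3)–C(sp2) bond at the unsubstituted allyl terminus. The closest known reaction type is the Suzuki–Miyaura allyl–alkenyl cross-coupling used to make skipped dienes. No ring is closed and no stereocentre is created; the three existing stereocentres are remote from the reacting atoms, and the alkenyl carbon sits on a fully substituted ring carbon that cannot epimerise. The step needs linear over branched regioselectivity and retention of both alkene geometries: the other allyl terminus is secondary and flanked by the 2-methyl group, the syn π-allyl isomer that leads to the E-trisubstituted alkene is the more stable one, and alkenyl boronates transfer with retention. Anhydrous fluoride should keep the γ-lactone closed, and the furan is inert to the catalyst.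

Compound list
1 | geranyl acetate, (E)-3,7-dimethylocta-2,6-dien-1-yl acetate | CC(C)=CCC/C(C)=C/COC(C)=O | starting material
2 | rac-(E)-5-(3,3-dimethyloxiran-2-yl)-3-methylpent-2-en-1-yl acetate | CC(=O)OC/C=C(\C)CCC1OC1(C)C | intermediate
3 | rac-(E)-6-hydroxy-3,7-dimethylocta-2,7-dien-1-yl acetate | CC(=O)OC/C=C(\C)CCC(O)C(C)=C | intermediate
4 | triethyl orthoacetate | CC(OCC)(OCC)OCC | starting material
5 | ethyl (4E,8E)-10-acetoxy-4,8-dimethyldeca-4,8-dienoate | CCOC(=O)CC/C(C)=C/CC/C(C)=C/COC(C)=O | intermediate
6 | ethyl 3-[(2R,3R)-3-[(E)-5-acetoxy-3-methylpent-3-en-1-yl]-2-methyloxiran-2-yl]propanoate | CCOC(=O)CC[C@@]1(C)O[C@@H]1CC/C(C)=C/COC(C)=O | intermediate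
7 | 3-[(2R,3R)-3-[(E)-5-hydroxy-3-methylpent-3-en-1-yl]-2-methyloxiran-2-yl]propanoic acid (formed as its lithium salt, freed on acidification, not isolated) | OC(=O)CC[C@@]1(C)O[C@@H]1CC/C(C)=C/CO | intermediate
8 | (S)-5-[(R,E)-1,6-dihydroxy-4-methylhex-4-en-1-yl]-5-methyldihydrofuran-2(3H)-one | OC/C=C(\C)CC[C@@H](O)[C@]1(C)CCC(=O)O1 | intermediate
9 | (S)-5-[(R)-1-hydroxy-3-[(2S,3S)-3-(hydroxymethyl)-2-methyloxiran-2-yl]propyl]-5-methyldihydrofuran-2(3H)-one (not isolated) | OC[C@@H]1O[C@@]1(C)CC[C@@H](O)[C@]2(C)CCC(=O)O2 | intermediate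
10 | (S)-5-[(2R,5R)-5-[(S)-1,2-dihydroxyethyl]-5-methyltetrahydrofuran-2-yl]-5-methyldihydrofuran-2(3H)-one | OC[C@H](O)[C@@]1(C)CC[C@H]([C@]2(C)CCC(=O)O2)O1 | intermediate
11 | (2R,5R)-2-methyl-5-[(S)-2-methyl-5-oxotetrahydrofuran-2-yl]tetrahydrofuran-2-carbaldehyde | O=C[C@@]1(C)CC[C@H]([C@]2(C)CCC(=O)O2)O1 | intermediate
12 | 2-(dichloromethyl)-4,4,5,5-tetramethyl-1,3,2-dioxaborolane | ClC(Cl)B1OC(C)(C)C(C)(C)O1 | starting material
13 | (S)-5-methyl-5-[(2R,5R)-5-methyl-5-[(E)-2-(4,4,5,5-tetramethyl-1,3,2-dioxaborolan-2-yl)ethenyl]tetrahydrofuran-2-yl]dihydrofuran-2(3H)-one | CC1(C)OB(/C=C/[C@@]2(C)CC[C@H]([C@]3(C)CCC(=O)O3)O2)OC1(C)C | intermediate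
14 | furan-3-ylmethanol | OCc1ccoc1 | starting material
15 | furan-3-ylmethyl methanesulfonate (not isolated) | CS(=O)(=O)OCc1ccoc1 | intermediate
16 | 3-(chloromethyl)furan | ClCc1ccoc1 | intermediate
17 | 2-methyl-2-vinyloxirane (racemic) | CC1(CO1)C=C | starting material
18 | furan-3-ylmethylmagnesium chloride (not isolated) | Cl[Mg]Cc1ccoc1 | intermediate
19 | (E)-5-(furan-3-yl)-2-methylpent-2-en-1-ol | OC/C(C)=C/CCc1ccoc1 | intermediate
20 | 3-[(E)-5-bromo-4-methylpent-3-en-1-yl]furan | BrC/C(C)=C/CCc1ccoc1 | intermediate
21 | (S)-5-[(2R,5R)-5-[(1E,4E)-7-(furan-3-yl)-4-methylhepta-1,4-dien-1-yl]-5-methyltetrahydrofuran-2-yl]-5-methyldihydrofuran-2(3H)-one | C/C(=C\CCc1ccoc1)C/C=C/[C@@]1(C)CC[C@H]([C@]2(C)CCC(=O)O2)O1 | target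

Total step count: 12. Longest linear sequence: 9 steps (steps 1–8, then step 12); the furan-bearing bromide takes 3 steps (steps 9–11).

Steps most likely to fail

Step 12. The coupling may suffer from attack at the substituted allyl terminus (branched diene), from syn/anti isomerisation of the π-allyl intermediate that erodes the geometry of the trisubstituted alkene, or from slow transmetalation and protodeboronation of the hindered boronate. The fallback sets out from aldehyde 11 and changes the nucleophile class. A CrCl2/LiI-mediated Hodgson olefination with Bu3SnCHBr2 in THF/DMF should give the (E)-alkenyl tributylstannane F1. A base-free Stille coupling of F1 with bromide 20 (Pd2(dba)3, AsPh3, THF, 50 °C) then comes back to the route at 21.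

Step 8. Addition of the bulky gem-dichromium reagent to the neopentyl-type α-alkoxy aldehyde may be slow, so that pinacol-type reductive dimerisation or simple reduction of the aldehyde competes. The fallback sets out from aldehyde 11. Ohira–Bestmann homologation (dimethyl (1-diazo-2-oxopropyl)phosphonate, K2CO3, MeOH, 0 °C → rt) should give the terminal alkyne F2. Copper-catalysed anti-Markovnikov protoboration of F2 (CuCl, Xantphos, NaOtBu (cat.), B2pin2, MeOH, THF, rt) then comes back to the route at 13.

Step 10. Wurtz-type homocoupling may compete during formation of the furylmethyl Grignard reagent, and direct SN2 opening or incomplete E selectivity may spoil the SN2′ opening. The fallback sets out from chloride 16 and builds the alkene by olefination instead. Alkylation of the lithium enolate of N-methoxy-N-methylacetamide (LiN(i-Pr)2, THF, −78 °C → rt) with 16 should give the Weinreb amide F3. Reduction with i-Bu2AlH (THF, −78 °C) gives 3-(furan-3-yl)propanal F4. Wittig olefination with Ph3P=C(CH3)CO2Et (CH2Cl2, rt) should give the (E)-enoate F5, and i-Bu2AlH (CH2Cl2, −78 °C) reduces F5 to come back to the route at 19.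

Further compounds
F1 | step 12 | tributyl[(E)-2-[(2R,5R)-2-methyl-5-[(S)-2-methyl-5-oxotetrahydrofuran-2-yl]tetrahydrofuran-2-yl]ethenyl]stannane | CCCC[Sn](CCCC)(CCCC)/C=C/[C@@]1(C)CC[C@H]([C@]2(C)CCC(=O)O2)O1
F2 | step 8 | (S)-5-[(2R,5R)-5-ethynyl-5-methyltetrahydrofuran-2-yl]-5-methyldihydrofuran-2(3H)-one | C#C[C@@]1(C)CC[C@H]([C@]2(C)CCC(=O)O2)O1
F3 | step 10 | 3-(furan-3-yl)-N-methoxy-N-methylpropanamide | CON(C)C(=O)CCc1ccoc1
F4 | step 10 | 3-(furan-3-yl)propanal | O=CCCc1ccoc1
F5 | step 10 | ethyl (E)-5-(furan-3-yl)-2-methylpent-2-enoate | CCOC(=O)/C(C)=C/CCc1ccoc1
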